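**Plan**
- Retrosynthesis: the pyran ring is cut first at O1–C2 (phenol displacing an activated benzylic carbinol). Ring A is then cut at C4a–C8a, C5–C6 and C8–C8a into a 2-prenyl-3-methoxycyclobutenone and a chiral 1-methoxyalkyne. Each of these is cut at the sp–sp3 bond next to a methoxyacetylide.
- Enabling feature: ring A (C4a–C8a) alternates oxygen at C5, C7 and C8a with carbon at C4a (the C4 chain) and C6 (prenyl), and carries H at C8. A vinylketene/ynol ether benzannulation delivers exactly this pattern: chain ortho to the new OH, alkyne OMe at C5, cyclobutenone substituents at C6 and C7.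
- Forward: sodium methoxyacetylide is prenylated and taken on with ketene to the cyclobutenone. In parallel the aryl chloropropyl ketone is reduced, silylated, converted to the iodide and alkylated with lithium methoxyacetylide. The benzannulation then builds ring A as a mono-phenol, and the pyran ring closes last.
- Stereochemistry: the only stereocentre (C2) is set as the (R)-carbinol by CBS reduction and inverted to (2S) in the final Mitsunobu etherification.

Key step: step 7

Remark: the target is taken as the (2S)-flavan drawn; ketene is generated from acetone in a ketene lamp and passed directly into the reaction solution.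

**Step 1**
Reactants: 1 2-chloro-1,1-dimethoxyethane; 2 1-bromo-3-methylbut-2-ene
Product: 4 1-methoxy-5-methylhex-4-en-1-yne, via sodium methoxyacetylide 3 (not isolated)
Conditions: NaNH2 (3.0 equiv), liq. NH3, −33 °C; then 2, −33 °C; NH4Cl quench
Reagents that add atoms: none
Why: Twofold elimination (MeOH, then HCl) and deprotonation by NaNH2 should give the alkoxyacetylide, which is alkylated by the primary allylic bromide in an SN2 reaction (classical alkoxyacetylide alkylation in liquid ammonia); exactly three equivalents of base avoid isomerisation of the skipped enyne.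

**Step 2**
Reactants: 4 1-methoxy-5-methylhex-4-en-1-yne; 5 acetone
Product: 7 3-methoxy-2-(3-methylbut-2-enyl)cyclobut-2-en-1-one, via ketene 6 (not isolated)
Conditions: 5 through a ketene lamp (glowing Ni–Cr filament, ca. 700 °C); gas stream into 4, MeCN, 0 °C → rt
Reagents that add atoms: none
Why: Ketene–ynol ether [2+2] cycloaddition; the nucleophilic alkyne carbon bearing the prenyl group should attack the ketene carbonyl carbon, which places prenyl at C2 and OMe at C3, while the isolated trisubstituted alkene is inert to ketene.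

**Step 3**
Reactants: 8 3-chloro-1-(4-methoxyphenyl)propan-1-one
Product: 9 (R)-3-chloro-1-(4-methoxyphenyl)propan-1-ol
Conditions: (S)-Me-CBS oxazaborolidine [(S)-1-methyl-3,3-diphenyltetrahydro-1H,3H-pyrrolo[1,2-c][1,3,2]oxazaborole] (10 mol %), BH3·SMe2, THF, 0 °C; MeOH, then aqueous work-up
Reagents that add atoms: none
Why: Corey–Bakshi–Shibata reduction of an aryl alkyl ketone; with aryl as the large group the (S)-catalyst should deliver hydride to the Si face and give the (R)-carbinol, as for 3-chloropropiophenones in general.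

**Step 4**
Reactants: 9 (R)-3-chloro-1-(4-methoxyphenyl)propan-1-ol
Product: 10 (R)-tert-butyl[3-chloro-1-(4-methoxyphenyl)propoxy]dimethylsilane
Conditions: TBSCl, imidazole, DMF, rt
Reagents that add atoms: tert-butyldimethylsilyl chloride (TBSCl), CC(C)(C)[Si](C)(C)Cl
Why: Standard silylation of a secondary alcohol; the TBS ether masks the carbinol against strong base and against ketene trapping later on, and no bond to the stereocentre is touched.

**Step 5**
Reactants: 10 (R)-tert-butyl[3-chloro-1-(4-methoxyphenyl)propoxy]dimethylsilane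
Product: 11 (R)-tert-butyl[3-iodo-1-(4-methoxyphenyl)propoxy]dimethylsilane
Conditions: NaI, 2-butanone, 80 °C
Reagents that add atoms: sodium iodide, [Na+].[I-]
Why: Finkelstein halide exchange at an unhindered primary carbon, driven by precipitation of NaCl, should give the more reactive alkylating agent without affecting the silyl ether.

**Step 6**
Reactants: 1 2-chloro-1,1-dimethoxyethane; 11 (R)-tert-butyl[3-iodo-1-(4-methoxyphenyl)propoxy]dimethylsilane
Product: 13 (R)-tert-butyl[5-methoxy-1-(4-methoxyphenyl)pent-4-ynyloxy]dimethylsilane, via lithium methoxyacetylide 12 (not isolated)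
Conditions: 1 (1.5 equiv), LiNEt2 (4.5 equiv, from Et2NH and n-BuLi), THF, 0 °C; then 11, DMPU, 0 °C → rt; NH4Cl quench
Reagents that add atoms: none
Why: Three equivalents of LiNEt2 per acetal should effect the two eliminations and the deprotonation that give the lithium alkoxyacetylide, which is alkylated by the primary iodide in an SN2 reaction in THF/DMPU (the amide-base route to 1-alkoxy-1-alkynes), a homogeneous medium that suits the lipophilic silyl ether better than liquid ammonia; no free amide remains to attack the iodide and the stereocentre is two carbons away from the reacting site.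

**Step 7**
Reactants: 7 3-methoxy-2-(3-methylbut-2-enyl)cyclobut-2-en-1-one; 13 (R)-tert-butyl[5-methoxy-1-(4-methoxyphenyl)pent-4-ynyloxy]dimethylsilane
Product: 18 (R)-2-[3-(tert-butyldimethylsilyloxy)-3-(4-methoxyphenyl)propyl]-3,5-dimethoxy-4-(3-methylbut-2-enyl)phenol, via vinylketene 14 (not isolated), via vinylcyclobutenone 15 (not isolated), via dienylketene 16 (not isolated), via cyclohexadienone 17 (not isolated)
Conditions: 7 (1.2 equiv), PhMe, 110 °C, sealed tube
Reagents that add atoms: none
Why: Heating should open 7 by 4π-electrocyclic cleavage to vinylketene 14, whose electrophilic carbonyl carbon (future C8a) is attacked by the nucleophilic, chain-bearing carbon of ynol ether 13 (future C4a) in a regiospecific [2+2] cycloaddition that also joins C6 to the methoxy-bearing alkyne carbon C5 and gives 15. Cyclobutenone 15 opens again (4π) to dienylketene 16, ring A closes by a thermally allowed disrotatory 6π electrocyclisation that forms C8–C8a, and dienone 17 tautomerises irreversibly to phenol 18. This is the Danheiser benzannulation of a cyclobutenone with an alkoxyalkyne, closest in type to annulations of 1-methoxyalkynes that carry functionalised chains. No stereocentre is created (the quaternary carbon of 15 is lost on ring opening) and the silylated (R)-carbinol is a remote spectator. The required regioselectivity rests on the polarisation of the ynol ether alone; chemoselectivity is secured by the TBS ether (no free hydroxyl to trap a ketene) and by the methyl ynol ether, which has no β-hydrogen for retro-ene fragmentation. The vinylogous-ester stabilisation of 7 is expected to slow the first ring opening relative to alkyl cyclobutenones, hence 110 °C.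

**Step 8**
Reactants: 18 (R)-2-[3-(tert-butyldimethylsilyloxy)-3-(4-methoxyphenyl)propyl]-3,5-dimethoxy-4-(3-methylbut-2-enyl)phenol
Product: 19 (R)-2-[3-hydroxy-3-(4-methoxyphenyl)propyl]-3,5-dimethoxy-4-(3-methylbut-2-enyl)phenol
Conditions: Bu4NF, THF, 0 °C → rt; aqueous work-up
Reagents that add atoms: none
Why: Fluoride-induced cleavage of the Si–O bond under non-acidic conditions should free the carbinol without ionising the 4-methoxybenzylic position, so the configuration is retained.

**Step 9**
Reactants: 19 (R)-2-[3-hydroxy-3-(4-methoxyphenyl)propyl]-3,5-dimethoxy-4-(3-methylbut-2-enyl)phenol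
Product: 21 (2S)-5,7-dimethoxy-2-(4-methoxyphenyl)-6-(3-methylbut-2-enyl)chroman, via oxyphosphonium phenoxide 20 (not isolated)
Conditions: PPh3, DIAD, PhMe, −20 → 0 °C
Reagents that add atoms: none
Why: Intramolecular Mitsunobu etherification; the only phenol of the molecule displaces the oxyphosphonium group in a 6-exo-tet SN2 closure with inversion, (R) → (2S), and the non-polar solvent and low temperature are chosen to suppress ionisation of the benzylic centre.

**Compound list**
1 | 2-chloro-1,1-dimethoxyethane (chloroacetaldehyde dimethyl acetal) | COC(CCl)OC | starting material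
2 | 1-bromo-3-methylbut-2-ene (prenyl bromide) | CC(C)=CCBr | starting material
3 | sodium methoxyacetylide | [Na+].[C-]#COC | intermediate (not isolated)
4 | 1-methoxy-5-methylhex-4-en-1-yne | COC#CCC=C(C)C | intermediate
5 | acetone | CC(C)=O | starting material
6 | ketene (ethenone) | C=C=O | intermediate (not isolated)
7 | 3-methoxy-2-(3-methylbut-2-enyl)cyclobut-2-en-1-one | COC1=C(CC=C(C)C)C(=O)C1 | intermediate
8 | 3-chloro-1-(4-methoxyphenyl)propan-1-one | COc1ccc(C(=O)CCCl)cc1 | starting material
9 | (R)-3-chloro-1-(4-methoxyphenyl)propan-1-ol | COc1ccc([C@H](O)CCCl)cc1 | intermediate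
10 | (R)-tert-butyl[3-chloro-1-(4-methoxyphenyl)propoxy]dimethylsilane | COc1ccc([C@H](O[Si](C)(C)C(C)(C)C)CCCl)cc1 | intermediate
11 | (R)-tert-butyl[3-iodo-1-(4-methoxyphenyl)propoxy]dimethylsilane | COc1ccc([C@H](O[Si](C)(C)C(C)(C)C)CCI)cc1 | intermediate
12 | lithium methoxyacetylide | [Li+].[C-]#COC | intermediate (not isolated)
13 | (R)-tert-butyl[5-methoxy-1-(4-methoxyphenyl)pent-4-ynyloxy]dimethylsilane | COc1ccc([C@H](O[Si](C)(C)C(C)(C)C)CCC#COC)cc1 | intermediate
14 | 3-methoxy-2-(3-methylbut-2-enyl)buta-1,3-dien-1-one (vinylketene) | C=C(OC)C(CC=C(C)C)=C=O | intermediate (not isolated)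
15 | 2-[(3R)-3-(tert-butyldimethylsilyloxy)-3-(4-methoxyphenyl)propyl]-3-methoxy-4-(1-methoxyethenyl)-4-(3-methylbut-2-enyl)cyclobut-2-en-1-one (both epimers at C4) | COc1ccc([C@H](O[Si](C)(C)C(C)(C)C)CCC2=C(OC)C(CC=C(C)C)(C(OC)=C)C2=O)cc1 | intermediate (not isolated)
16 | 2-[(3R)-3-(tert-butyldimethylsilyloxy)-3-(4-methoxyphenyl)propyl]-3,5-dimethoxy-4-(3-methylbut-2-enyl)hexa-1,3,5-trien-1-one (dienylketene) | COc1ccc([C@H](O[Si](C)(C)C(C)(C)C)CCC(=C=O)C(OC)=C(CC=C(C)C)C(OC)=C)cc1 | intermediate (not isolated)
17 | 2-[(3R)-3-(tert-butyldimethylsilyloxy)-3-(4-methoxyphenyl)propyl]-3,5-dimethoxy-4-(3-methylbut-2-enyl)cyclohexa-2,4-dien-1-one | COc1ccc([C@H](O[Si](C)(C)C(C)(C)C)CCC2=C(OC)C(CC=C(C)C)=C(OC)CC2=O)cc1 | intermediate (not isolated)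
18 | (R)-2-[3-(tert-butyldimethylsilyloxy)-3-(4-methoxyphenyl)propyl]-3,5-dimethoxy-4-(3-methylbut-2-enyl)phenol | COc1ccc([C@H](O[Si](C)(C)C(C)(C)C)CCc2c(O)cc(OC)c(CC=C(C)C)c2OC)cc1 | intermediate
19 | (R)-2-[3-hydroxy-3-(4-methoxyphenyl)propyl]-3,5-dimethoxy-4-(3-methylbut-2-enyl)phenol | COc1ccc([C@H](O)CCc2c(O)cc(OC)c(CC=C(C)C)c2OC)cc1 | intermediate
20 | [(1R)-3-[4,6-dimethoxy-5-(3-methylbut-2-enyl)-2-oxidophenyl]-1-(4-methoxyphenyl)propoxy]triphenylphosphonium (zwitterion) | COc1ccc([C@H](O[P+](c2ccccc2)(c2ccccc2)c2ccccc2)CCc2c([O-])cc(OC)c(CC=C(C)C)c2OC)cc1 | intermediate (not isolated)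
21 | (2S)-5,7-dimethoxy-2-(4-methoxyphenyl)-6-(3-methylbut-2-enyl)chroman | COc1ccc([C@@H]2CCc3c(cc(OC)c(CC=C(C)C)c3OC)O2)cc1 | target

**Count**
Total: 9 steps. Longest linear sequence: 7 steps (8 → 9 → 10 → 11 → 13 → 18 → 19 → 21, steps 3–9); the cyclobutenone arm (steps 1–2) joins at step 7.

**Steps most likely to fail, with fallbacks**

Step 7. The first electrocyclic opening may be too slow, because the 3-methoxy group stabilises cyclobutenone 7 as a vinylogous ester. At the higher temperature then needed, ketene oligomerisation and acylation of the product phenol by the vinylketene would compete. The fallback keeps the benzannulation but makes vinylketene 14 at room temperature by a photochemical Wolff rearrangement (the diazo ketone variant of the same annulation). It sets out from alkyne 13 and returns to the route at 14, and so at 18.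
- Commercial 5-methylhex-4-enoic acid is converted (carbonyldiimidazole, MeNHOMe·HCl) into N-methoxy-N,5-dimethylhex-4-enamide F1.
- Addition of 1-methoxyvinyllithium (methyl vinyl ether, t-BuLi, THF, −78 → 0 °C) should give 2-methoxy-7-methylocta-1,6-dien-3-one F2.
- Detrifluoroacetylative diazo transfer follows: LiN(SiMe3)2 and 2,2,2-trifluoroethyl trifluoroacetate give 1,1,1-trifluoro-5-methoxy-3-(3-methylbut-2-enyl)hex-5-ene-2,4-dione F3, which with MsN3, Et3N and water in MeCN gives 4-diazo-2-methoxy-7-methylocta-1,6-dien-3-one F4.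
- Irradiation of F4 with 13 (CH2Cl2, rt, 300 nm) should generate 14 by migration of the methoxyvinyl group and give 15; brief heating in PhMe (80–110 °C) then completes the sequence to 18.

Step 9. The oxyphosphonium intermediate 20 may partly ionise to a 4-methoxybenzylic cation before the phenoxide attacks, which would erode the enantiomeric purity or lead to elimination. The fallback forms O1–C8a instead of O1–C2, so that no substitution takes place at the stereocentre. It sets out from 19 and returns at 21.
- Phenol-selective triflation (PhNTf2, K2CO3, THF) should give (R)-2-[3-hydroxy-3-(4-methoxyphenyl)propyl]-3,5-dimethoxy-4-(3-methylbut-2-enyl)phenyl trifluoromethanesulfonate F5.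
- Because a closure with retention needs the opposite carbinol configuration, the alcohol is oxidised (Dess–Martin periodinane) to 3,5-dimethoxy-2-[3-(4-methoxyphenyl)-3-oxopropyl]-4-(3-methylbut-2-enyl)phenyl trifluoromethanesulfonate F6.
- Asymmetric transfer hydrogenation (RuCl[(S,S)-TsDPEN](p-cymene), HCO2H/Et3N), which leaves the prenyl alkene alone, should give (S)-2-[3-hydroxy-3-(4-methoxyphenyl)propyl]-3,5-dimethoxy-4-(3-methylbut-2-enyl)phenyl trifluoromethanesulfonate F7.
- Palladium-catalysed intramolecular aryl etherification (Pd(OAc)2, 2-(di-tert-butylphosphino)-1,1'-binaphthyl, Cs2CO3, PhMe, 70 °C) should close the pyran ring with retention to give 21.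

Step 2. Dimerisation and polymerisation of ketene may outrun the cycloaddition, and the small, heat-sensitive cyclobutenone may be lost on isolation. The fallback attaches the prenyl group to a preformed four-membered ring by cross-coupling. It sets out from prenyl bromide 2 and returns at 7.
- Bromide 2 with Bu3SnLi (THF, −78 °C) gives tributyl(3-methylbut-2-enyl)stannane F8.
- Commercial 3-ethoxycyclobut-2-en-1-one is brominated (NBS, CH2Cl2, 0 °C) to 2-bromo-3-ethoxycyclobut-2-en-1-one F9.
- Stille coupling of F9 with F8 (Pd2(dba)3, P(2-furyl)3, THF, 45 °C) should give 3-ethoxy-2-(3-methylbut-2-enyl)cyclobut-2-en-1-one F10.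
- Mild hydrolysis (dilute HCl, THF, rt) gives the symmetrical dione as its enol, 3-hydroxy-2-(3-methylbut-2-enyl)cyclobut-2-en-1-one F11, and O-methylation with Me3SiCHN2 (MeOH/PhMe) gives 7 as the only possible regioisomer.

**Further compounds**
F1 | step 7 | N-methoxy-N,5-dimethylhex-4-enamide | CON(C)C(=O)CCC=C(C)C
F2 | step 7 | 2-methoxy-7-methylocta-1,6-dien-3-one | C=C(OC)C(=O)CCC=C(C)C
F3 | step 7 | 1,1,1-trifluoro-5-methoxy-3-(3-methylbut-2-enyl)hex-5-ene-2,4-dione | C=C(OC)C(=O)C(CC=C(C)C)C(=O)C(F)(F)F
F4 | step 7 | 4-diazo-2-methoxy-7-methylocta-1,6-dien-3-one | C=C(OC)C(=O)C(=[N+]=[N-])CC=C(C)C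
F5 | step 9 | (R)-2-[3-hydroxy-3-(4-methoxyphenyl)propyl]-3,5-dimethoxy-4-(3-methylbut-2-enyl)phenyl trifluoromethanesulfonate | COc1ccc([C@H](O)CCc2c(OS(=O)(=O)C(F)(F)F)cc(OC)c(CC=C(C)C)c2OC)cc1
F6 | step 9 | 3,5-dimethoxy-2-[3-(4-methoxyphenyl)-3-oxopropyl]-4-(3-methylbut-2-enyl)phenyl trifluoromethanesulfonate | COc1ccc(C(=O)CCc2c(OS(=O)(=O)C(F)(F)F)cc(OC)c(CC=C(C)C)c2OC)cc1
F7 | step 9 | (S)-2-[3-hydroxy-3-(4-methoxyphenyl)propyl]-3,5-dimethoxy-4-(3-methylbut-2-enyl)phenyl trifluoromethanesulfonate | COc1ccc([C@@H](O)CCc2c(OS(=O)(=O)C(F)(F)F)cc(OC)c(CC=C(C)C)c2OC)cc1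
F8 | step 2 | tributyl(3-methylbut-2-enyl)stannane | CCCC[Sn](CCCC)(CCCC)CC=C(C)C
F9 | step 2 | 2-bromo-3-ethoxycyclobut-2-en-1-one | CCOC1=C(Br)C(=O)C1
F10 | step 2 | 3-ethoxy-2-(3-methylbut-2-enyl)cyclobut-2-en-1-one | CCOC1=C(CC=C(C)C)C(=O)C1
F11 | step 2 | 3-hydroxy-2-(3-methylbut-2-enyl)cyclobut-2-en-1-one | OC1=C(CC=C(C)C)C(=O)C1
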